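**Strategy.** The route rests on cutting the unbranched (CH2)12 tether at C7–C8 of the tridecanoic acid chain (C1 = carboxyl carbon, C13 on furan C2), a CH2–CH2 bond six bonds from both the carboxyl carbon and furan C2. The key step forges it by copper-catalysed C(sp3)–C(sp3) coupling of a furan-bearing hexyl Grignard reagent with the chloromagnesium salt of 7-bromoheptanoic acid and releases the free acid directly, with no protecting group or redox adjustment. It exploits the inertness of the 2,3,5-trialkylfuran ring (O1, C2–C5, only C4–H free) to basic organometallics. Its precursor, 2-(6-chlorohexyl)-3-methyl-5-pentylfuran, comes from 4-methyl-2-pentylfuran, itself made by silver-catalysed cyclodehydration of an alkynediol.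

Key step: step 4

Remark: the target has no stereocentre and no stereogenic double bond. Compounds 1, 2, 7 and 10 are assumed to be purchasable; hydroxyacetone is dried and distilled before use.

**Step 1**
Reactants: 1 hept-1-yne; 2 hydroxyacetone (1-hydroxypropan-2-one)
Product: 4 rac-2-methylnon-3-yne-1,2-diol, via lithium hept-1-yn-1-ide 3 (not isolated)
Conditions: 1 (2.4 equiv), n-BuLi (2.3 equiv), THF, −78 → 0 °C; then 2 (1 equiv), −78 → 0 °C; H2O
Reagents that add atoms: none
Why: Alkynylation of a ketone by 1,2-addition of a lithium acetylide, in which the first equivalent of 3 only deprotonates the hydroxyl of 2 and the second should add to the carbonyl faster than the weakly basic acetylide enolises it; the tertiary carbinol centre forms as a racemate and is erased in step 2.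

**Step 2**
Reactants: 4 rac-2-methylnon-3-yne-1,2-diol
Product: 6 4-methyl-2-pentylfuran, via dihydrofuranol 5 (not isolated)
Conditions: AgNO3 on silica gel (10 mol %), CH2Cl2, rt, dark
Reagents that add atoms: none
Why: Silver(I)-catalysed 5-endo-dig hydroalkoxylation of the alkyne by the primary hydroxyl, followed by aromatising loss of water from the tertiary alcohol (cyclodehydration of a 3-alkyne-1,2-diol to a furan), should place the pentyl-bearing alkyne carbon at C2 and the methyl-bearing carbinol carbon at C4 without ambiguity.

**Step 3**
Reactants: 6 4-methyl-2-pentylfuran; 7 1-bromo-6-chlorohexane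
Product: 9 2-(6-chlorohexyl)-3-methyl-5-pentylfuran, via furyllithium 8 (not isolated)
Conditions: n-BuLi (1.1 equiv), TMEDA, THF, −78 → 0 °C; then 7 (1.3 equiv), −78 °C → rt; H2O
Reagents that add atoms: none
Why: α-Lithiation of the furan at its only free α-position (C5 of 6) followed by SN2 alkylation of the furyllithium, which should take the bromide end of 7 and leave the slower primary chloride for Grignard formation.

**Step 4**
Reactants: 9 2-(6-chlorohexyl)-3-methyl-5-pentylfuran; 10 7-bromoheptanoic acid
Product: 13 13-(3-methyl-5-pentylfuran-2-yl)tridecanoic acid, via furylhexylmagnesium chloride 11 (not isolated), via chloromagnesium 7-bromoheptanoate 12 (not isolated)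
Conditions: 9, Mg, I2 (cat.), THF, reflux; separately 10, MeMgCl (1.0 equiv), THF, −20 °C; then 11 (1.2 equiv) onto 12, Li2CuCl4 (3 mol %), THF, −20 °C → rt; cold 1 M HCl to pH 3
Reagents that add atoms: none
Why: Li2CuCl4 is reduced by 11 to an alkylcopper(I)/cuprate species that attacks the primary C–Br carbon of 12 in an SN2-type oxidative addition, and reductive elimination from the resulting dialkylcopper(III) forges the C7–C8 CH2–CH2 bond and returns Cu(I). The closest known reaction type is the Kochi–Tamura copper-catalysed coupling of alkyl Grignard reagents with primary alkyl bromides, in its variant run on halomagnesium salts of ω-bromoalkanoic acids. No ring is closed and no stereocentre is formed. The step needs chemoselectivity for the C–Br carbon over the carboxyl carbon, secured by carrying the acid as magnesium carboxylate 12, which a Grignard reagent should not attack at −20 °C. It also needs cross-coupling to outrun homocoupling and β-hydride elimination, which the unhindered primary–primary pairing and the low temperature favour. The trialkylfuran ring and the chain methylenes are inert to these basic conditions, and the acid is released on brief, mildly acidic work-up.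

**Compound list**
1 | hept-1-yne | CCCCCC#C | starting material
2 | hydroxyacetone (1-hydroxypropan-2-one) | CC(=O)CO | starting material
3 | lithium hept-1-yn-1-ide | CCCCCC#C[Li] | intermediate
4 | rac-2-methylnon-3-yne-1,2-diol | CCCCCC#CC(C)(O)CO | intermediate
5 | rac-3-methyl-5-pentyl-2,3-dihydrofuran-3-ol | CCCCCC1=CC(C)(O)CO1 | intermediate
6 | 4-methyl-2-pentylfuran | CCCCCc1cc(C)co1 | intermediate
7 | 1-bromo-6-chlorohexane | ClCCCCCCBr | starting material
8 | (3-methyl-5-pentylfuran-2-yl)lithium | CCCCCc1cc(C)c([Li])o1 | intermediate
9 | 2-(6-chlorohexyl)-3-methyl-5-pentylfuran | CCCCCc1cc(C)c(CCCCCCCl)o1 | intermediate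
10 | 7-bromoheptanoic acid | OC(=O)CCCCCCBr | starting material
11 | [6-(3-methyl-5-pentylfuran-2-yl)hexyl]magnesium chloride | CCCCCc1cc(C)c(CCCCCC[Mg]Cl)o1 | intermediate
12 | chloromagnesium 7-bromoheptanoate | BrCCCCCCC(=O)O[Mg]Cl | intermediate
13 | 13-(3-methyl-5-pentylfuran-2-yl)tridecanoic acid | CCCCCc1cc(C)c(CCCCCCCCCCCCC(=O)O)o1 | target

**Total step count:** 4
**Longest linear sequence:** 4 steps (1 → 4 → 6 → 9 → 13)

**Steps most likely to fail**

Step 4. The magnesium carboxylate may stay largely undissolved in THF, so that the coupling is slow and is outrun by homocoupling, β-hydride elimination or protonation of the Grignard reagent. The fallback sets out from 9 and makes the same C7–C8 bond as a C(sp)–C(sp3) bond. Finkelstein exchange (NaI, acetone, reflux) should give 2-(6-iodohexyl)-3-methyl-5-pentylfuran F1. The dilithio derivative of commercial hept-6-ynoic acid (n-BuLi, 2.1 equiv, THF/DMPU, −78 → 0 °C) is then alkylated at the acetylide carbon with F1 to give 13-(3-methyl-5-pentylfuran-2-yl)tridec-6-ynoic acid F2. Hydrogenation of the triple bond (H2, 1 atm, Pd/C, EtOAc, rt, stopped after two equivalents) should leave the far less reactive trialkylfuran intact and comes back to the route at 13.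

Step 3. The SN2 reaction of the furyllithium, which carries a neighbouring methyl group, may be sluggish, letting E2 elimination or lithium–bromine exchange on the dihalide compete and returning protonated furan. The fallback sets out from 6 and replaces alkylation by cross-coupling. Bromination at the free α-position (NBS, DMF, −20 °C) should give 2-bromo-3-methyl-5-pentylfuran F3, used without storage. Negishi coupling of F3 with commercial (6-chlorohexyl)zinc bromide (Pd(dppf)Cl2 cat., THF, rt → 50 °C) comes back to the route at 9.

Step 1. The lithium alkoxide of unprotected hydroxyacetone may aggregate or enolise and self-condense, so that the carbonyl addition stalls. The fallback sets out from 1 (through acetylide 3) and uses a different furan precursor. Addition to chloroacetone (THF, −78 °C) should give the lithium alkoxide of rac-1-chloro-2-methylnon-3-yn-2-ol F4, which closes on warming to rac-2-(hept-1-yn-1-yl)-2-methyloxirane F5. Gold-catalysed cycloisomerisation of this alkynyl oxirane (AuCl3, 5 mol %, MeCN, rt) comes back to the route at 6, replacing steps 1 and 2.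

**Further compounds**
F1 | step 4 | 2-(6-iodohexyl)-3-methyl-5-pentylfuran | CCCCCc1cc(C)c(CCCCCCI)o1
F2 | step 4 | 13-(3-methyl-5-pentylfuran-2-yl)tridec-6-ynoic acid | CCCCCc1cc(C)c(CCCCCCC#CCCCCC(=O)O)o1
F3 | step 3 | 2-bromo-3-methyl-5-pentylfuran | CCCCCc1cc(C)c(Br)o1
F4 | step 1 | rac-1-chloro-2-methylnon-3-yn-2-ol | CCCCCC#CC(C)(O)CCl
F5 | step 1 | rac-2-(hept-1-yn-1-yl)-2-methyloxirane | CCCCCC#CC1(C)CO1
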